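Over the 80 min allowed, the flask differs from Friday's run in one charge: X stands at 0.700 equiv instead of 1 equiv, while L and its feed stay the same.

all flasks: L 0.50 M (fed, over 2.5 min)
- Friday's: X 1 equiv; run made earlier; the fed solution adds 0.25 times the starting volume
- flask: X 0.700 equiv; the fed solution adds 0.25 times the starting volume; time 80 min

Friday's run (percent of the L charged)

| time / min | D / % | Z / % | L / % |
|---|---|---|---|
| 3.00 | 15.7 | 0.2 | 81.9 |
| 6.00 | 36.0 | 0.6 | 57.2 |
| 10.0 | 53.2 | 2.8 | 36.8 |
| 12.0 | 59.3 | 2.8 | 29.5 |
| 15.0 | 64.3 | 5.8 | 21.7 |

(scatter of a reading: 0.3 percentage points)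

- when, up to 80 min, the flask holds most D
- the amount of D, in percent of the L charged, at that time
- earliest time at which at least nineteen twentieths of that best amount are there, in min
- latest time at which they still are, in min

- amounts are per litre of the starting volume; all of the dose is in the solution fed
- steps that have been proposed: L -> D; X -> J; D + J -> Z; 2 J -> G; L <-> E

1. No proposed step takes L and X together. So I expect the same L curve in the flask as on Friday, and the same sum of D and Z at each time. Friday's reading of that sum is 70.1% at 15.0 min.

2. Now the balance of X. Each Z costs one J, each J comes from one X, and a pair of J lost to G makes no Z. Z, in percent of the L charged, therefore stays at or below the equivalents of X. I call this the X ceiling: 70.0% in the flask, against 100% on Friday. For making Z, X is the limiting reagent of the flask, charged in less than one equivalent to L.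

3. Once L and E have both gone over to D, D and Z share the whole charge of L, so D in the flask keeps at least 30.0%, whereas Friday's balance gives a floor of 0%.

4. Friday's Z reads 5.8% at 15.0 min, far below its ceiling. I therefore expect the ceiling of the flask to act on the tail and not on the rise, with a broad peak of D that falls afterwards and stays at or above the floor.

The forecast puts 73% at 24 min, with the window from 17 min to 33 min, and adds: “The late side is uncertain”.

    L → D (k = 0.00170 s⁻¹)
    X → J (k = 3.00 × 10⁻⁴ s⁻¹)
    D + J → Z (k = 0.00360 L mol⁻¹ s⁻¹)
    2 J → G (k = 0.00450 L mol⁻¹ s⁻¹)
    L ⇌ E (K = 0.360, k = 2.90 × 10⁻⁴ s⁻¹)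

The flask holds 74.2% of D at 29.3 min, with the window from 18.6 min to 48.6 min. At 800 min, with X at 0%, the flask has Z at 55.8%, below the ceiling, and D at 44.2%, above the floor. The missing 14 percentage points is X spent on G: D + J → Z uses J 2.3 times as fast as 2 J → G at 8.41 min, and 4.5 times as fast at 80.0 min. With 2.80 equiv of X the ceiling is 280%, and that neighbour holds Z at 75.1% and D at 23.4% at 80.0 min.

(All runs are calculated for substances that don't exist, noise included.)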